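**Retrosynthetic overview**
1. Enone C=C, formed last: Claisen–Schmidt condensation of 3-lavandulyl-2,4-dihydroxyacetophenone (carried as its diacetate) with salicylaldehyde.
2. Aryl–CH2 bond: Negishi coupling of the lavandulylzinc reagent with 3-iodo-2,4-diacetoxyacetophenone (iodine placed between the two hydroxyls of 2,4-dihydroxyacetophenone).
3. Stereocentre: lavandulyl iodide ⇐ (R)-lavandulol ⇐ pantolactone ester. The key step is the formation of the acyl C–O bond of this ester by adding (R)-pantolactone to isopropenyl(prenyl)ketene; the accompanying α-protonation sets the only stereocentre, stereoconvergently from racemic lavandulic acid.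
4. Racemic lavandulic acid ⇐ dianion of 3-methylbut-2-enoic acid + prenyl bromide.
5. Rings: none is built; both benzene rings are bought.

Assumption: the target is taken exactly as drawn. Its stereocentre is (S) by the CIP rules and has the spatial arrangement of (R)-lavandulol and (R)-lavandulic acid (the descriptor changes only because aryl-CH2 ranks below isopropenyl, whereas CH2OH, CH2I and CO2R rank above it).

**Route**

Step 1
Reactants: 1 3-methylbut-2-enoic acid; 2 prenyl bromide (1-bromo-3-methylbut-2-ene)
Product: 4 (±)-lavandulic acid, via dilithium dienediolate 3 (not isolated)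
Conditions: LiN(iPr)2 (2.2 equiv), THF, −78 → 0 °C; then 2, −78 °C → rt; aq. HCl work-up
Reagents that add atoms: none
Why: Alkylation of a carboxylic acid dienediolate, in which the dilithium dianion attacks the allylic bromide by SN2 through its α-carbon (the kinetic site of lithium dienolates), moving the double bond out of conjugation and giving the lavandulyl skeleton as a racemate, which is acceptable because the centre is erased in step 2.

Step 2
Reactants: 4 (±)-lavandulic acid; 5 (R)-pantolactone
Product: 8 (R)-pantolactonyl (R)-lavandulate, via acid chloride 6 (not isolated), via ketene 7 (not isolated)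
Conditions: (COCl)2, DMF (cat.), CH2Cl2, 0 °C → rt, evaporate; Me2NEt (3 equiv), toluene, −20 °C, 30 min; then 5, −78 → −40 °C
Reagents that add atoms: none
Why: Proposed new method: stereoconvergent esterification through a ketene, in which the amine dehydrochlorinates the racemic β,γ-unsaturated acid chloride to the achiral isopropenyl(prenyl)ketene and then relays addition of the (R)-pantolactone O–H across the ketene (O to the carbonyl carbon, which makes the new acyl C–O bond, H to the α-carbon), the proton being delivered to the prochiral dienolate carbon from within a hydrogen-bonded complex with the chiral hydroxy-lactone that tells the flat, conjugating isopropenyl group from the sp3 prenyl CH2, so that both enantiomers of the acid converge on the (2R) ester while kinetic α-protonation keeps the alkene deconjugated; the closest known reaction type is the amine-mediated addition of pantolactone or lactate esters to aryl(alkyl)ketenes made from racemic 2-arylpropanoyl chlorides, where (R)-pantolactone gives (R) esters with high dr, and the alkenyl(alkyl)ketene is the untested substrate class (isopropenyl in the role of aryl, prenyl CH2 in that of methyl), any minor diastereomer being removed by chromatography.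

Step 3
Reactants: 8 (R)-pantolactonyl (R)-lavandulate
Product: 9 (R)-lavandulol
Conditions: LiAlH4, Et2O, 0 °C; then H2O
Reagents that add atoms: none
Why: Hydride reduction of both ester carbonyls releases the primary alcohol and turns the auxiliary into a water-soluble triol, and since hydride addition is far faster than α-deprotonation the stereocentre is kept.

Step 4
Reactants: 9 (R)-lavandulol
Product: 10 (R)-lavandulyl iodide
Conditions: PPh3, I2, imidazole, CH2Cl2, 0 °C → rt, dark
Reagents that add atoms: iodine, II
Why: Appel iodination of the primary alcohol by SN2 at the CH2 group, one carbon away from the stereocentre, which is untouched.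

Step 5
Reactants: 11 2,4-dihydroxyacetophenone
Product: 12 1-(2,4-dihydroxy-3-iodophenyl)ethan-1-one
Conditions: I2 (0.4 equiv), HIO3 (0.2 equiv), EtOH/H2O, 35 °C
Reagents that add atoms: iodine, II; iodic acid, OI(=O)=O
Why: Oxidative electrophilic aromatic iodination, directed to the carbon between the two hydroxyls because chelation of the 2-OH to the carbonyl makes that position the most nucleophilic one of resacetophenone (as in its C-alkylation and Claisen chemistry), with the minor 5-iodo isomer removed by crystallisation.

Step 6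
Reactants: 12 1-(2,4-dihydroxy-3-iodophenyl)ethan-1-one
Product: 13 4-acetyl-2-iodo-1,3-phenylene diacetate
Conditions: Ac2O (3 equiv), pyridine, DMAP (5 mol %), CH2Cl2, rt
Reagents that add atoms: acetic anhydride, CC(=O)OC(C)=O
Why: DMAP-catalysed O-acetylation masks the two acidic phenols, which would protonate the organozinc reagent, as esters that fall off by themselves in the basic last step.

Step 7
Reactants: 10 (R)-lavandulyl iodide; 13 4-acetyl-2-iodo-1,3-phenylene diacetate
Product: 15 4-acetyl-2-[(2S)-5-methyl-2-(prop-1-en-2-yl)hex-4-en-1-yl]-1,3-phenylene diacetate, via alkylzinc iodide 14 (not isolated)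
Conditions: Zn dust (activated), LiCl, THF, 30 °C; then 13 (1.2 equiv), Pd(OAc)2 (2 mol %), SPhos (4 mol %), THF, 25 → 45 °C
Reagents that add atoms: none
Why: Negishi sp3–sp2 cross-coupling, in which zinc inserts into the primary C–I bond, the alkylzinc iodide tolerates the ketone and the aryl acetates, and the bulky electron-rich biarylphosphine makes reductive elimination from the hindered aryl(alkyl)palladium faster than β-hydride elimination, so the β-stereocentre is carried through unchanged (only its descriptor changes from R to S).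

Step 8
Reactants: 15 4-acetyl-2-[(2S)-5-methyl-2-(prop-1-en-2-yl)hex-4-en-1-yl]-1,3-phenylene diacetate; 16 salicylaldehyde
Product: 18 (2E)-1-{2,4-dihydroxy-3-[(2S)-5-methyl-2-(prop-1-en-2-yl)hex-4-en-1-yl]phenyl}-3-(2-hydroxyphenyl)prop-2-en-1-one, via dihydroxy ketone 17 (not isolated)
Conditions: KOH (50 % aq.), EtOH, 0 °C, 30 min; then 16 (1.5 equiv), rt, 48 h, argon, dark; cold dilute HCl to pH 5
Reagents that add atoms: none
Why: Saponification of the two aryl acetates followed by Claisen–Schmidt (crossed aldol) condensation of the methyl ketone enolate with the non-enolisable aldehyde and E1cB dehydration to the thermodynamically favoured E-enone, under conditions where the allylic stereocentre is not acidic.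

**Compound list**
1 | 3-methylbut-2-enoic acid (senecioic acid) | CC(C)=CC(=O)O | starting material
2 | prenyl bromide (1-bromo-3-methylbut-2-ene) | CC(C)=CCBr | starting material
3 | dilithium 3-methylbuta-1,3-diene-1,1-bis(olate) | [Li+].[Li+].[O-]C([O-])=CC(C)=C | intermediate
4 | (±)-lavandulic acid, rac-5-methyl-2-(prop-1-en-2-yl)hex-4-enoic acid | CC(C)=CCC(C(C)=C)C(=O)O | intermediate
5 | (R)-pantolactone, (3R)-3-hydroxy-4,4-dimethyloxolan-2-one | CC1(C)COC(=O)[C@@H]1O | starting material
6 | rac-5-methyl-2-(prop-1-en-2-yl)hex-4-enoyl chloride | CC(C)=CCC(C(C)=C)C(Cl)=O | intermediate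
7 | isopropenyl(prenyl)ketene, 3-methyl-2-(3-methylbut-2-en-1-yl)buta-1,3-dien-1-one | CC(C)=CCC(=C=O)C(C)=C | intermediate
8 | (R)-pantolactonyl (R)-lavandulate, (3R)-4,4-dimethyl-2-oxooxolan-3-yl (2R)-5-methyl-2-(prop-1-en-2-yl)hex-4-enoate | C=C(C)[C@@H](CC=C(C)C)C(=O)O[C@H]1C(=O)OCC1(C)C | intermediate
9 | (R)-lavandulol, (2R)-5-methyl-2-(prop-1-en-2-yl)hex-4-en-1-ol | C=C(C)[C@@H](CC=C(C)C)CO | intermediate
10 | (R)-lavandulyl iodide, (3R)-3-(iodomethyl)-2,6-dimethylhepta-1,5-diene | C=C(C)[C@@H](CC=C(C)C)CI | intermediate
11 | 2,4-dihydroxyacetophenone (resacetophenone) | CC(=O)c1ccc(O)cc1O | starting material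
12 | 1-(2,4-dihydroxy-3-iodophenyl)ethan-1-one | CC(=O)c1ccc(O)c(I)c1O | intermediate
13 | 4-acetyl-2-iodo-1,3-phenylene diacetate | CC(=O)Oc1ccc(C(C)=O)c(OC(C)=O)c1I | intermediate
14 | [(2R)-5-methyl-2-(prop-1-en-2-yl)hex-4-en-1-yl]zinc iodide | C=C(C)[C@@H](CC=C(C)C)C[Zn]I | intermediate
15 | 4-acetyl-2-[(2S)-5-methyl-2-(prop-1-en-2-yl)hex-4-en-1-yl]-1,3-phenylene diacetate | C=C(C)[C@@H](CC=C(C)C)Cc1c(OC(C)=O)ccc(C(C)=O)c1OC(C)=O | intermediate
16 | salicylaldehyde (2-hydroxybenzaldehyde) | O=Cc1ccccc1O | starting material
17 | 1-{2,4-dihydroxy-3-[(2S)-5-methyl-2-(prop-1-en-2-yl)hex-4-en-1-yl]phenyl}ethan-1-one (present as its potassium phenoxide in the flask) | C=C(C)[C@@H](CC=C(C)C)Cc1c(O)ccc(C(C)=O)c1O | intermediate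
18 | (2E)-1-{2,4-dihydroxy-3-[(2S)-5-methyl-2-(prop-1-en-2-yl)hex-4-en-1-yl]phenyl}-3-(2-hydroxyphenyl)prop-2-en-1-one | C=C(C)[C@@H](CC=C(C)C)Cc1c(O)ccc(C(=O)/C=C/c2ccccc2O)c1O | target

**Step count and risks**
Total steps: 8 (isolated products 4, 8, 9, 10, 12, 13, 15, 18). Longest linear sequence: 6 steps (1 → 2 → 3 → 4 → 7 → 8); steps 5 and 6 form the two-step arene branch.

Most likely to fail:

Step 2 (the proposed ketene esterification). The diastereoselectivity, and even the sense of induction, are untested for an alkenyl(alkyl)ketene, and the ketene may dimerise before it is trapped. The fallback uses known chemistry, an auxiliary-controlled enolate alkylation in place of ketene protonation; it sets out from 2 and comes back at 9. (4R)-4-Benzyl-1,3-oxazolidin-2-one is N-acylated with commercial 3-methylbut-2-enoyl chloride (n-BuLi, THF, −78 °C) to (4R)-4-benzyl-3-(3-methylbut-2-enoyl)-1,3-oxazolidin-2-one F1. NaN(SiMe3)2 (THF, −78 °C) gives the chelated Z-dienolate, which 2 alkylates at the α-carbon on the face away from the benzyl group, with deconjugation (Evans alkylation), to (4R)-4-benzyl-3-[(2R)-5-methyl-2-(prop-1-en-2-yl)hex-4-enoyl]-1,3-oxazolidin-2-one F2. LiBH4 (Et2O, 1 equiv H2O, 0 °C) then cleaves the auxiliary and delivers 9.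

Step 7 (Negishi coupling). The iodide is flanked by two ortho substituents, and β-hydride elimination from the alkylpalladium would cost material as a diene or erode the ee. The fallback is a polar SN2 arylation without a transition metal, with the ketone introduced afterwards; it sets out from 10 and comes back at 17. Commercial 1,3-bis(methoxymethoxy)benzene is lithiated between the two ether groups (n-BuLi, THF, 0 °C) to 2-lithio-1,3-bis(methoxymethoxy)benzene F3, which is alkylated by 10 (THF, −78 °C → rt) to 2-[(2S)-5-methyl-2-(prop-1-en-2-yl)hex-4-en-1-yl]-1,3-bis(methoxymethoxy)benzene F4. A second directed ortho-lithiation (n-BuLi, TMEDA, THF, 0 °C) gives 4-lithio-2-[(2S)-5-methyl-2-(prop-1-en-2-yl)hex-4-en-1-yl]-1,3-bis(methoxymethoxy)benzene F5, which is acetylated with N-methoxy-N-methylacetamide to 1-{2,4-bis(methoxymethoxy)-3-[(2S)-5-methyl-2-(prop-1-en-2-yl)hex-4-en-1-yl]phenyl}ethan-1-one F6. Brief treatment with dilute HCl in MeOH at rt removes both acetal groups and gives 17, now isolated, which is condensed with 16 under the conditions of step 8.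

Step 8 (unprotected Claisen–Schmidt condensation). Both partners are phenoxides, so the aldol is slow and retro-aldol and air oxidation compete on the most valuable intermediate. The fallback inverts the order of bond formation: the enone is made first on cheap material, the lavandulyl group is introduced last, and the final step is a mild deacetylation. It sets out from 12 and comes back at 18. Ketone 12 is condensed with 16 (KOH, EtOH/H2O, rt) to (2E)-1-(2,4-dihydroxy-3-iodophenyl)-3-(2-hydroxyphenyl)prop-2-en-1-one F7. Ac2O/pyridine converts it into 2-[(1E)-3-(2,4-diacetoxy-3-iodophenyl)-3-oxoprop-1-en-1-yl]phenyl acetate F8. Negishi coupling of F8 with alkylzinc iodide 14 under the conditions of step 7 gives the triacetate of the target F9. K2CO3 in MeOH at 0 °C removes the three acetates and gives 18.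

**Further compounds**
F1 | step 2 | (4R)-4-benzyl-3-(3-methylbut-2-enoyl)-1,3-oxazolidin-2-one | CC(C)=CC(=O)N1[C@H](Cc2ccccc2)COC1=O
F2 | step 2 | (4R)-4-benzyl-3-[(2R)-5-methyl-2-(prop-1-en-2-yl)hex-4-enoyl]-1,3-oxazolidin-2-one | C=C(C)[C@@H](CC=C(C)C)C(=O)N1[C@H](Cc2ccccc2)COC1=O
F3 | step 7 | 2-lithio-1,3-bis(methoxymethoxy)benzene | COCOc1cccc(OCOC)c1[Li]
F4 | step 7 | 2-[(2S)-5-methyl-2-(prop-1-en-2-yl)hex-4-en-1-yl]-1,3-bis(methoxymethoxy)benzene | C=C(C)[C@@H](CC=C(C)C)Cc1c(OCOC)cccc1OCOC
F5 | step 7 | 4-lithio-2-[(2S)-5-methyl-2-(prop-1-en-2-yl)hex-4-en-1-yl]-1,3-bis(methoxymethoxy)benzene | C=C(C)[C@@H](CC=C(C)C)Cc1c(OCOC)ccc([Li])c1OCOC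
F6 | step 7 | 1-{2,4-bis(methoxymethoxy)-3-[(2S)-5-methyl-2-(prop-1-en-2-yl)hex-4-en-1-yl]phenyl}ethan-1-one | C=C(C)[C@@H](CC=C(C)C)Cc1c(OCOC)ccc(C(C)=O)c1OCOC
F7 | step 8 | (2E)-1-(2,4-dihydroxy-3-iodophenyl)-3-(2-hydroxyphenyl)prop-2-en-1-one | O=C(/C=C/c1ccccc1O)c1ccc(O)c(I)c1O
F8 | step 8 | 2-[(1E)-3-(2,4-diacetoxy-3-iodophenyl)-3-oxoprop-1-en-1-yl]phenyl acetate | CC(=O)Oc1ccccc1/C=C/C(=O)c1ccc(OC(C)=O)c(I)c1OC(C)=O
F9 | step 8 | 2-[(1E)-3-{2,4-diacetoxy-3-[(2S)-5-methyl-2-(prop-1-en-2-yl)hex-4-en-1-yl]phenyl}-3-oxoprop-1-en-1-yl]phenyl acetate | C=C(C)[C@@H](CC=C(C)C)Cc1c(OC(C)=O)ccc(C(=O)/C=C/c2ccccc2OC(C)=O)c1OC(C)=O
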